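**Remark on the chemistry (assumption):** the SMILES is read as the single isomer 1R,2S,3R,4S,8R,9Z,12S,13R in the cembrane-type numbering defined in the first section; the enantiomer of each chiral catalyst or ligand named below is the one that delivers the stated configuration.

## Analysis of the target

The target is a C20 cembranolide. Numbering used throughout: C1–C14 form the 14-membered carbocycle; C15 (lactone α-carbon), C16 (C=O) and C17 (exo-methylene) sit on C1; methyls C18, C19, C20 sit on C4, C8, C12. An ether oxygen joins C3 and C13, which cuts the carbocycle into a 2,6-cis-tetrahydropyran (O, C3, C2, C1, C14, C13) and a bridging 12-membered oxacycle (O, C3–C13). An α-methylene-γ-butyrolactone (O–C2, C1, C15, C16) is cis-fused to the tetrahydropyran at C1–C2, on the face opposite the nine-carbon bridge.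

There are seven stereocentres (C1 R, C2 S, C3 R, C4 S, C8 R, C12 S, C13 R) and one Z-olefin (C9=C10). C1–C4 form a contiguous array: the lactone is cis at C1/C2, the C2 and C3 oxygens are anti, and O3/Me-4 are syn. C12 and C13 carry vicinal oxygens in the relationship left by trans opening of an (E)-12,13-epoxide. C8 is an isolated tertiary allylic carbinol, remote from the rest.

Sensitive groups are the methylene lactone (Michael acceptor, easily reduced, base-labile) and the tertiary allylic alcohol at C8. With a Z-olefin in place, O8 sits within reach of C12.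

The difficulties are the bridged bicyclic ether inside a macrocycle, a Z-olefin wedged between a quaternary carbinol and a CH2, and two tertiary carbinol centres that cannot relay stereochemistry to each other.

The feature the route exploits: O links C3 and C13; C13 is flanked by the tertiary carbinol C12; and C3 and C13 are 1,5-related through C2–C1–C14. This is the retron of a transannular 6-exo opening of a (12S,13S)-12,13-epoxide by a C3 hydroxyl across the 14-membered carbocycle. The C9=C10 olefin can be carried through that step as a ring alkyne, which fixes the Z geometry later and keeps O8 away from the epoxide.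

## Retrosynthetic reasoning

**C9=C10 (32 ⇐ 31).** The Z-olefin is taken back to the ring alkyne 31. cis-Addition of hydrogen to a cycloalkyne can only give the Z-alkene, so the geometry is not left to a ring-closing olefination.

**O–C13, the key disconnection (31/30 ⇐ 28 via 29).** The ether bond is cut, not a C–C bond of the macrocycle. This removes the tetrahydropyran, the oxa-bridge and the C12/C13 stereocentres in one operation and leaves 28, a plain 14-membered lactone-fused carbocycle with one (E)-trisubstituted olefin. Forward, an asymmetric epoxidation must choose one face of C12=C13, and the C3 hydroxyl must then open the epoxide 29 at C13 in the 6-exo mode with inversion.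

**C9≡C10 ring closure (28 ⇐ 27 ⇐ 26).** The carbocycle is opened at the alkyne by ring-closing alkyne metathesis of the bis(methylalkyne) 26. The 14-membered ring is unstrained, and the alkyne termini tolerate the lactone, the silyl ether and the aminoxy group.

**C1–C2 with the lactone (26 ⇐ 14 + 24).** A zinc-mediated allylation joins the two halves and makes the methylene lactone in the same step. It must give the syn adduct (cis-lactone, from the Z-bromide 24 through a chair transition state) and add anti to the C3 oxygen of 14 (Felkin–Anh, secured by a bulky, non-chelating aminoxy group).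

**C3–O and C4 (14 ⇐ 13 ⇐ 12 ⇐ 9 + 10).** The C3 oxygen comes from catalyst-controlled α-oxyamination of aldehyde 13. The C4 methyl centre comes from a copper-catalysed asymmetric conjugate addition of the Grignard reagent of bromide 9 to crotonate 10. Both centres are set by catalysts because C8 is too far away to help.

**C8 (9 ⇐ 5 ⇐ 3 ⇐ 2 ⇐ 1).** The tertiary propargylic carbinol is taken from geraniol (1): asymmetric epoxidation fixes the C–O centre, and base-induced fragmentation of the epoxy chloride 3 turns C1–C2 of geraniol into the alkyne without touching that centre. Ozonolysis of the remaining olefin then reveals C5.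

**Eastern half (24 ⇐ 23 ⇐ 20 + 21; 19 ⇐ 17 ⇐ 15 + 16).** The (Z)-bromomethyl enoate 24 comes from the hydroxy-methylene ester 23 by bromination with allylic transposition. The (E)-C12=C13 olefin with its methyl comes from syn-carboalumination of the terminal alkyne of the skipped diyne 17.

## Alternatives that were turned down

**Alternative 1: ring-closing olefin metathesis at C9=C10 (the textbook route).** The tetrahydropyran and lactone are completed first, and the seco-diene A1 (vinyl on C8, allyl on C12) is closed with a ruthenium or molybdenum carbene. Turned down because the new bond must be Z and one terminus is a vinyl group on the quaternary carbinol C8. Kinetically Z-selective catalysts do not accept such hindered olefins, and a 12-membered ring has no built-in Z preference under thermodynamic control. The hardest stereochemical element would be left to chance in the last C–C bond formation.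

**Alternative 2: macrocyclising intramolecular Barbier allylation at C1–C2.** The open-chain ω-formyl bromomethyl-enoate A2 would close the 14-membered ring and the lactone together. Turned down for three reasons:
- A2 must carry an α-oxygenated, epimerisable aldehyde and an allylic bromide at the two ends of one chain, both unveiled late in a linear sequence.
- The (9Z)-olefin must already be in place, so the two halves can no longer be joined through the C1–C2 bond, and convergence is lost.
- The facial selectivity at C2 would be governed by macrocycle conformation, not by a predictable Felkin model.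

**Alternative 3: oxonium ylide formation/[2,3]-sigmatropic rearrangement.** A metal carbenoid from diazoketone A3 would attack the C13 crotyl ether oxygen; the [2,3]-shift would give tetrahydropyranone A4 and set C3 and C4 as a pair. Turned down for three reasons:
- The shift leaves C5=C6 as a terminal vinyl group, which cannot be joined to C7 without losing a carbon or adding an olefin that must later be told apart from C9=C10 and the methylene lactone.
- The C2 ketone of A4 needs four to five further steps (alkylation at C1, reduction, lactonisation, methylenation) to become the lactone.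
- The 2,6-relationship in six-membered ylide rearrangements is not reliably cis, and the macrocycle is still unmade.

The precursor costs more than the step wins.

Key step: step 18

## Route

**Step 1**
Reactants: 1 geraniol [(2E)-3,7-dimethylocta-2,6-dien-1-ol]
Product: 2 (2R,3R)-2,3-epoxygeraniol {[(2R,3R)-3-methyl-3-(4-methylpent-3-en-1-yl)oxiran-2-yl]methanol}
Conditions: Ti(OiPr)4 (cat.), D-(−)-diethyl tartrate, t-BuOOH, 4 Å MS, CH2Cl2, −20 °C
Reagents that add atoms: tert-butyl hydroperoxide, CC(C)(C)OO
Why: Sharpless asymmetric epoxidation of an (E)-trisubstituted allylic alcohol; the D-tartrate complex delivers oxygen to the face that gives the (2R,3R)-epoxide, whose tertiary C–O centre becomes C8.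

**Step 2**
Reactants: 2 (2R,3R)-2,3-epoxygeraniol
Product: 3 (2S,3R)-2-(chloromethyl)-3-methyl-3-(4-methylpent-3-en-1-yl)oxirane
Conditions: PPh3, CCl4, NaHCO3, reflux
Reagents that add atoms: carbon tetrachloride, ClC(Cl)(Cl)Cl
Why: Appel chlorination of the primary alcohol under neutral conditions; SN2 at CH2 leaves the epoxide and both stereocentres untouched (the C2 descriptor changes only by CIP priority).

**Step 3**
Reactants: 3 (2S,3R)-2-(chloromethyl)-3-methyl-3-(4-methylpent-3-en-1-yl)oxirane
Product: 5 (4R)-4,8-dimethylnon-7-en-2-yn-4-ol, via dilithiated (R)-dehydrolinalool 4 (not isolated)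
Conditions: n-BuLi (3.3 equiv), THF, −40 → −20 °C; then MeI, DMPU, −20 °C → rt
Reagents that add atoms: iodomethane, CI
Why: Base-induced fragmentation of a 2,3-epoxy chloride to a propargylic alcohol (deprotonation α to Cl, E1cB epoxide opening, dehydrochlorination), then C-methylation of the acetylide of the dianion; the tertiary C–O bond is never broken, so C8 keeps the R configuration.

**Step 4**
Reactants: 5 (4R)-4,8-dimethylnon-7-en-2-yn-4-ol
Product: 6 triethyl{[(4R)-4,8-dimethylnon-7-en-2-yn-4-yl]oxy}silane
Conditions: TESOTf, 2,6-lutidine, CH2Cl2, 0 °C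
Reagents that add atoms: triethylsilyl trifluoromethanesulfonate, CC[Si](CC)(CC)OS(=O)(=O)C(F)(F)F
Why: Silyl triflate silylation of a hindered tertiary alcohol; the ether protects the carbinol through Grignard formation and alkyne metathesis.

**Step 5**
Reactants: 6 triethyl{[(4R)-4,8-dimethylnon-7-en-2-yn-4-yl]oxy}silane
Product: 8 (4R)-4-methyl-4-(triethylsilyloxy)hept-5-yn-1-ol, via silyloxy heptynal 7 (not isolated)
Conditions: O3, CH2Cl2–MeOH, −78 °C (indicator end point); then NaBH4, −78 → 0 °C
Reagents that add atoms: ozone, [O-][O+]=O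
Why: Ozonolysis is chemoselective for the electron-rich trisubstituted olefin over the internal alkyne; reductive work-up gives the primary alcohol at C5.

**Step 6**
Reactants: 8 (4R)-4-methyl-4-(triethylsilyloxy)hept-5-yn-1-ol
Product: 9 {[(4R)-7-bromo-4-methylhept-2-yn-4-yl]oxy}triethylsilane
Conditions: CBr4, PPh3, CH2Cl2, 0 °C
Reagents that add atoms: carbon tetrabromide, BrC(Br)(Br)Br
Why: Appel bromination of a primary alcohol; the tertiary silyl ether and the alkyne are inert.

**Step 7**
Reactants: 9 {[(4R)-7-bromo-4-methylhept-2-yn-4-yl]oxy}triethylsilane; 10 methyl (E)-but-2-enoate (methyl crotonate)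
Product: 12 methyl (3S,7R)-3,7-dimethyl-7-(triethylsilyloxy)dec-8-ynoate, via alkylmagnesium bromide 11 (not isolated)
Conditions: Mg, THF; then CuI (cat.), Tol-BINAP (cat., enantiomer that gives 3S), t-BuOMe, −40 °C
Reagents that add atoms: none
Why: Copper/bisphosphine-catalysed asymmetric conjugate addition of a Grignard reagent to an enoate; the ligand controls the face of the crotonate and so sets C4, and the remote C8 centre has no say.

**Step 8**
Reactants: 12 methyl (3S,7R)-3,7-dimethyl-7-(triethylsilyloxy)dec-8-ynoate
Product: 13 (3S,7R)-3,7-dimethyl-7-(triethylsilyloxy)dec-8-ynal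
Conditions: DIBAL-H (1.05 equiv), CH2Cl2, −78 °C
Reagents that add atoms: none
Why: Partial reduction of the methyl ester through the stable aluminium hemiacetal at low temperature; the β-stereocentre is not epimerisable.

**Step 9**
Reactants: 13 (3S,7R)-3,7-dimethyl-7-(triethylsilyloxy)dec-8-ynal
Product: 14 (2R,3S,7R)-3,7-dimethyl-2-[(2,2,6,6-tetramethylpiperidin-1-yl)oxy]-7-(triethylsilyloxy)dec-8-ynal
Conditions: TEMPO, CuCl2 (cat.), 5-benzyl-2-tert-butyl-3-methylimidazolidin-4-one·TFA (cat., enantiomer that gives 2R), air, acetone, −10 °C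
Reagents that add atoms: TEMPO, CC1(C)CCCC(C)(C)N1[O]
Why: Enamine/copper-catalysed enantioselective α-oxyamination of an aldehyde; the catalyst shields one enamine face and sets C3 (R), and the hindered aminoxy group then serves as a non-chelating protecting group for the next step.

**Step 10**
Reactants: 15 propargyl bromide (3-bromoprop-1-yne); 16 prop-1-yn-1-ylmagnesium bromide
Product: 17 hexa-1,4-diyne
Conditions: CuCl (cat.), THF, 0 °C → rt
Reagents that add atoms: none
Why: Copper-catalysed propargyl–alkynyl coupling (SN2 at the propargylic carbon), the standard entry to skipped diynes.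

**Step 11**
Reactants: 17 hexa-1,4-diyne
Product: 19 (3E)-4-methylnon-3-en-6-yn-1-ol, via alkenyldimethylalane 18 (not isolated)
Conditions: Me3Al, Cp2ZrCl2 (cat.), CH2Cl2, 0 °C → rt; then n-BuLi, THF, −30 °C; ethylene oxide, → rt
Reagents that add atoms: trimethylaluminium, C[Al](C)C; ethylene oxide, C1CO1
Why: Negishi zirconium-catalysed carboalumination adds Me and Al syn across the terminal alkyne only (internal alkynes are much slower), which fixes the (E)-C12=C13 geometry; the alanate then opens oxirane with retention at the alkenyl carbon.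

**Step 12**
Reactants: 19 (3E)-4-methylnon-3-en-6-yn-1-ol
Product: 20 (3E)-4-methylnon-3-en-6-ynal
Conditions: Dess–Martin periodinane, NaHCO3, CH2Cl2, 0 °C; used at once
Reagents that add atoms: none
Why: Dess–Martin oxidation under buffered, non-basic conditions gives the β,γ-unsaturated aldehyde without migration of the olefin into conjugation.

**Step 13**
Reactants: 20 (3E)-4-methylnon-3-en-6-ynal; 21 methyl propiolate
Product: 23 methyl (5E)-3-hydroxy-6-methyl-2-methylidenedec-5-en-8-ynoate (racemic at C3), via α-aluminoacrylate 22 (not isolated)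
Conditions: DIBAL-H, NMO, THF, 0 °C, then 21; then 20, 0 °C → rt
Reagents that add atoms: none
Why: Vinylalumination: α-selective hydroalumination of the propiolate gives an α-aluminoacrylate that adds 1,2 to the aldehyde, delivering the Morita–Baylis–Hillman-type adduct within minutes and without the amine base that would isomerise the β,γ-unsaturated aldehyde; the carbinol centre is destroyed in step 14.

**Step 14**
Reactants: 23 methyl (5E)-3-hydroxy-6-methyl-2-methylidenedec-5-en-8-ynoate
Product: 24 methyl (2Z,5E)-2-(bromomethyl)-6-methyldeca-2,5-dien-8-ynoate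
Conditions: NBS, Me2S, CH2Cl2, 0 °C → rt
Reagents that add atoms: N-bromosuccinimide, O=C1CCC(=O)N1Br
Why: Corey–Kim-type activation of the allylic alcohol and SN2′ displacement by bromide gives the 2-(bromomethyl)enoate with the chain trans to the ester (Z), the thermodynamically preferred isomer for adducts of this type.

**Step 15**
Reactants: 14 (2R,3S,7R)-3,7-dimethyl-2-[(2,2,6,6-tetramethylpiperidin-1-yl)oxy]-7-(triethylsilyloxy)dec-8-ynal; 24 methyl (2Z,5E)-2-(bromomethyl)-6-methyldeca-2,5-dien-8-ynoate
Product: 26 (4R,5S)-5-[(1R,2S,6R)-2,6-dimethyl-1-[(2,2,6,6-tetramethylpiperidin-1-yl)oxy]-6-(triethylsilyloxy)non-7-yn-1-yl]-3-methylidene-4-[(2E)-3-methylhept-2-en-5-yn-1-yl]oxolan-2-one, via syn-hydroxy ester 25 (not isolated)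
Conditions: Zn dust, THF–sat. aq. NH4Cl, 0 °C → rt; then PPTS (cat.), CH2Cl2, rt
Reagents that add atoms: none
Why: Barbier (Dreiding–Schmidt) allylation: the allylzinc attacks through its γ-carbon (C1) in a chair transition state, the (Z)-bromide giving the syn adduct and hence the cis-lactone (C1 R); Felkin–Anh addition anti to the bulky, non-chelating α-aminoxy group sets C2 (S) anti to the C3 oxygen; the syn-hydroxy ester lactonises.

**Step 16**
Reactants: 26 (the bis(methylalkyne) lactone of step 15)
Product: 27 (1R,2S,3R,4S,8R,12E)-3-[(2,2,6,6-tetramethylpiperidin-1-yl)oxy]-8-(triethylsilyloxy)cembra-12,15(17)-dien-9-yn-16,2-olide (14-membered cycloalkyne)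
Conditions: Mo(≡CC6H4OMe-4)(OSiPh3)3 (cat.), 5 Å MS, toluene (2 mM), 80 °C
Reagents that add atoms: none
Why: Ring-closing alkyne metathesis of two methyl-capped alkynes; but-2-yne is trapped by the sieves, the 14-membered ring is unstrained, and the catalyst class tolerates esters, silyl ethers and olefins.

**Step 17**
Reactants: 27 (the cycloalkyne of step 16)
Product: 28 (1R,2S,3R,4S,8R,12E)-3-hydroxy-8-(triethylsilyloxy)cembra-12,15(17)-dien-9-yn-16,2-olide
Conditions: Zn dust, AcOH–THF–H2O, rt → 40 °C
Reagents that add atoms: none
Why: Reductive cleavage of the N–O bond of the alkoxyamine by zinc in acetic acid frees the C3 hydroxyl; the alkyne, the acrylate-type olefin and the lactone are not reduced under these conditions.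

**Step 18**
Reactants: 28 (the C3 alcohol of step 17)
Product: 30 (1R,2S,3R,4S,8R,12S,13R)-3,13-epoxy-12-hydroxy-8-(triethylsilyloxy)cembr-15(17)-en-9-yn-16,2-olide, via 12,13-epoxide 29 (not isolated)
Conditions: L-fructose-derived Shi ketone (cat.), Oxone, K2CO3, Bu4NHSO4, MeCN–DMM–aq. buffer (pH ≈ 10.5), −5 °C; then CSA (cat.), CH2Cl2, 0 °C
Reagents that add atoms: Oxone (potassium peroxymonosulfate), [K+].OOS(=O)(=O)[O-]
Why: Shi epoxidation then transannular epoxide-opening etherification: the chiral dioxirane transfers oxygen through a spiro transition state to the only electron-rich olefin, the (E)-trisubstituted C12=C13, while the ring alkyne and the acrylate-type C15=C17 are inert, and catalyst control is relied on for the (12S,13S)-epoxide 29. Acid then activates 29 and the C3 hydroxyl attacks C13 anti to the breaking C–O bond (inversion at C13, retention at C12), so C12 (S) and C13 (R) are set together by the epoxide face. The tetrahydropyran closes in the 6-exo-tet mode across the 14-membered ring; the competing 7-endo attack at tertiary C12 would give an oxepane and is disfavoured by ring size. The closest known reaction types are Shi epoxidation/epoxy-alcohol cyclisation in polyether synthesis and transannular epoxide openings of cembranoid macrocycles. The cis-fused lactone holds C3 and C14 on the same face and so places O3 next to C13. The linear C8–C9≡C10–C11 unit, with O8 also silylated, keeps the C8 oxygen away from C12, so the six-membered O8–C12 ether that a (9Z)-olefin would permit cannot form. The step needs face selectivity in the epoxidation (from the catalyst) and 6-exo regioselectivity (from ring size and the unhindered secondary C13).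

**Step 19**
Reactants: 30 (the bridged cycloalkyne of step 18)
Product: 31 (1R,2S,3R,4S,8R,12S,13R)-3,13-epoxy-8,12-dihydroxycembr-15(17)-en-9-yn-16,2-olide
Conditions: HF·pyridine, THF–pyridine, 0 °C → rt
Reagents that add atoms: none
Why: Buffered fluoride desilylation of the tertiary triethylsilyl ether; non-basic, so the methylene lactone is not attacked.

**Step 20**
Reactants: 31 (the diol cycloalkyne of step 19)
Product: 32 (1R,2S,3R,4S,8R,9Z,12S,13R)-3,13-epoxy-8,12-dihydroxycembra-9,15(17)-dien-16,2-olide (CNP0146755.1)
Conditions: Zn(Cu/Ag), MeOH–H2O, 45 °C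
Reagents that add atoms: none
Why: cis-Semi-reduction of an alkyne activated by the free propargylic hydroxyl with activated zinc; cis-addition to the ring alkyne gives only the (9Z)-olefin and stops at the alkene, and the conjugated methylene lactone is not reduced by this reagent.

## Compound list

1 | geraniol, (2E)-3,7-dimethylocta-2,6-dien-1-ol | OC/C=C(\C)CCC=C(C)C | starting material
2 | [(2R,3R)-3-methyl-3-(4-methylpent-3-en-1-yl)oxiran-2-yl]methanol | OC[C@H]1O[C@]1(C)CCC=C(C)C | intermediate
3 | (2S,3R)-2-(chloromethyl)-3-methyl-3-(4-methylpent-3-en-1-yl)oxirane | ClC[C@H]1O[C@]1(C)CCC=C(C)C | intermediate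
4 | dilithium (3R)-3,7-dimethyloct-6-en-1-yn-1-ide-3-olate | [Li]C#C[C@](C)(O[Li])CCC=C(C)C | intermediate
5 | (4R)-4,8-dimethylnon-7-en-2-yn-4-ol | CC#C[C@](C)(O)CCC=C(C)C | intermediate
6 | triethyl{[(4R)-4,8-dimethylnon-7-en-2-yn-4-yl]oxy}silane | CC#C[C@](C)(O[Si](CC)(CC)CC)CCC=C(C)C | intermediate
7 | (4R)-4-methyl-4-(triethylsilyloxy)hept-5-ynal | CC#C[C@](C)(O[Si](CC)(CC)CC)CCC=O | intermediate
8 | (4R)-4-methyl-4-(triethylsilyloxy)hept-5-yn-1-ol | CC#C[C@](C)(O[Si](CC)(CC)CC)CCCO | intermediate
9 | {[(4R)-7-bromo-4-methylhept-2-yn-4-yl]oxy}triethylsilane | CC#C[C@](C)(O[Si](CC)(CC)CC)CCCBr | intermediate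
10 | methyl (E)-but-2-enoate | C/C=C/C(=O)OC | starting material
11 | [(4R)-4-methyl-4-(triethylsilyloxy)hept-5-yn-1-yl]magnesium bromide | CC#C[C@](C)(O[Si](CC)(CC)CC)CCC[Mg]Br | intermediate
12 | methyl (3S,7R)-3,7-dimethyl-7-(triethylsilyloxy)dec-8-ynoate | CC#C[C@](C)(O[Si](CC)(CC)CC)CCC[C@H](C)CC(=O)OC | intermediate
13 | (3S,7R)-3,7-dimethyl-7-(triethylsilyloxy)dec-8-ynal | CC#C[C@](C)(O[Si](CC)(CC)CC)CCC[C@H](C)CC=O | intermediate
14 | (2R,3S,7R)-3,7-dimethyl-2-[(2,2,6,6-tetramethylpiperidin-1-yl)oxy]-7-(triethylsilyloxy)dec-8-ynal | CC#C[C@](C)(O[Si](CC)(CC)CC)CCC[C@H](C)[C@@H](ON1C(C)(C)CCCC1(C)C)C=O | intermediate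
15 | 3-bromoprop-1-yne | C#CCBr | starting material
16 | prop-1-yn-1-ylmagnesium bromide | CC#C[Mg]Br | starting material
17 | hexa-1,4-diyne | C#CCC#CC | intermediate
18 | dimethyl[(1E)-2-methylhex-1-en-4-yn-1-yl]alumane | CC#CC/C(C)=C/[Al](C)C | intermediate
19 | (3E)-4-methylnon-3-en-6-yn-1-ol | CC#CC/C(C)=C/CCO | intermediate
20 | (3E)-4-methylnon-3-en-6-ynal | CC#CC/C(C)=C/CC=O | intermediate
21 | methyl propiolate | C#CC(=O)OC | starting material
22 | methyl 2-(diisobutylalumanyl)prop-2-enoate | C=C(C(=O)OC)[Al](CC(C)C)CC(C)C | intermediate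
23 | methyl (5E)-3-hydroxy-6-methyl-2-methylidenedec-5-en-8-ynoate (racemic) | CC#CC/C(C)=C/CC(O)C(=C)C(=O)OC | intermediate
24 | methyl (2Z,5E)-2-(bromomethyl)-6-methyldeca-2,5-dien-8-ynoate | CC#CC/C(C)=C/C/C=C(\CBr)C(=O)OC | intermediate
25 | methyl (3R,4S,5R,6S,10R)-4-hydroxy-6,10-dimethyl-2-methylidene-3-[(2E)-3-methylhept-2-en-5-yn-1-yl]-5-[(2,2,6,6-tetramethylpiperidin-1-yl)oxy]-10-(triethylsilyloxy)tridec-11-ynoate | COC(=O)C(=C)[C@@H](C/C=C(\C)CC#CC)[C@H](O)[C@H](ON1C(C)(C)CCCC1(C)C)[C@@H](C)CCC[C@@](C)(O[Si](CC)(CC)CC)C#CC | intermediate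
26 | (4R,5S)-5-[(1R,2S,6R)-2,6-dimethyl-1-[(2,2,6,6-tetramethylpiperidin-1-yl)oxy]-6-(triethylsilyloxy)non-7-yn-1-yl]-3-methylidene-4-[(2E)-3-methylhept-2-en-5-yn-1-yl]oxolan-2-one | C=C1C(=O)O[C@H]([C@H](ON2C(C)(C)CCCC2(C)C)[C@@H](C)CCC[C@@](C)(O[Si](CC)(CC)CC)C#CC)[C@@H]1C/C=C(\C)CC#CC | intermediate
27 | (1R,2S,3R,4S,8R,12E)-3-[(2,2,6,6-tetramethylpiperidin-1-yl)oxy]-8-(triethylsilyloxy)cembra-12,15(17)-dien-9-yn-16,2-olide | C=C1C(=O)O[C@@H]2[C@H](ON3C(C)(C)CCCC3(C)C)[C@@H](C)CCC[C@@](C)(O[Si](CC)(CC)CC)C#CC/C(C)=C/C[C@H]12 | intermediate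
28 | (1R,2S,3R,4S,8R,12E)-3-hydroxy-8-(triethylsilyloxy)cembra-12,15(17)-dien-9-yn-16,2-olide | C=C1C(=O)O[C@@H]2[C@H](O)[C@@H](C)CCC[C@@](C)(O[Si](CC)(CC)CC)C#CC/C(C)=C/C[C@H]12 | intermediate
29 | (1R,2S,3R,4S,8R,12S,13S)-12,13-epoxy-3-hydroxy-8-(triethylsilyloxy)cembr-15(17)-en-9-yn-16,2-olide | C=C1C(=O)O[C@@H]2[C@H](O)[C@@H](C)CCC[C@@](C)(O[Si](CC)(CC)CC)C#CC[C@]3(C)O[C@H]3C[C@H]12 | intermediate
30 | (1R,2S,3R,4S,8R,12S,13R)-3,13-epoxy-12-hydroxy-8-(triethylsilyloxy)cembr-15(17)-en-9-yn-16,2-olide | C=C1C(=O)O[C@@H]2[C@@H]3O[C@H](C[C@H]12)[C@@](C)(O)CC#C[C@](C)(O[Si](CC)(CC)CC)CCC[C@@H]3C | intermediate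
31 | (1R,2S,3R,4S,8R,12S,13R)-3,13-epoxy-8,12-dihydroxycembr-15(17)-en-9-yn-16,2-olide | C=C1C(=O)O[C@@H]2[C@@H]3O[C@H](C[C@H]12)[C@@](C)(O)CC#C[C@](C)(O)CCC[C@@H]3C | intermediate
32 | (1R,2S,3R,4S,8R,9Z,12S,13R)-3,13-epoxy-8,12-dihydroxycembra-9,15(17)-dien-16,2-olide (CNP0146755.1) | C=C1C(=O)O[C@@H]2[C@@H]3O[C@H](C[C@H]12)[C@@](C)(O)C/C=C\[C@](C)(O)CCC[C@@H]3C | target

## Step count and least certain steps

Total step count: 20. Longest linear sequence: 15 steps (steps 1–9 and 15–20, from geraniol 1); the eastern half takes 5 steps (10–14).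

**Step 18 (key step).** Two things may go wrong. The macrocycle may expose mainly one face of C12=C13, so that conformational bias overrides the catalyst and the wrong epoxide face is oxidised. The transannular closure may also be slow enough for intermolecular or 7-endo opening, or for hydrolysis of the lactone at the pH of the epoxidation, to compete. The fallback builds the tetrahydropyran before the ring: it sets out from 26 and returns at 30. Zinc in acetic acid on 26 gives the open-chain C3 alcohol (hydroxy diyne lactone) F1. Epoxidation of F1 with the same ketone, now on a conformationally free olefin under plain reagent control, and acid-promoted 6-exo closure give the tetrahydropyran-fused lactone with two methylalkyne arms F2. Ring-closing alkyne metathesis of F2, whose arms are held cis on the pyran chair, gives 30.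

**Step 15.** Facial control at the aldehyde may be incomplete (loss of Felkin selectivity, or partial epimerisation of the α-aminoxy centre), or the syn/anti ratio may erode through allylzinc isomerisation. The fallback replaces the open Barbier process by a closed, reagent-controllable allylboration: it sets out from 24 and returns at 26. Palladium-catalysed borylation of 24 with bis(pinacolato)diboron gives the linear allylboronate (methyl 2-(boronylmethyl)dienynoate) F3. Allylboration of 14 with F3 through a Zimmerman–Traxler chair (Z-crotyl-type geometry gives syn), if needed under a chiral phosphoric acid that dictates the aldehyde face, and acid lactonisation give 26.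

**Step 7.** Enantiofacial discrimination of the small crotonate by the copper/bisphosphine catalyst may be insufficient with this functionalised Grignard reagent. The fallback uses auxiliary control: it sets out from 9 (through Grignard 11) and returns at 12. Copper-mediated addition of 11 to (S)-3-[(E)-but-2-enoyl]-4-phenyloxazolidin-2-one, anti to the phenyl group of the chelated s-cis imide, gives the N-acyl oxazolidinone F4. Methanolysis of F4 with a magnesium methoxide gives 12.

**Step 20.** Reduction of the hindered ring alkyne may be slow, or conjugate reduction of the methylene lactone or over-reduction may set in. The fallback is a two-stage syn-hydrosilylation/protodesilylation: it sets out from 31 and returns at 32. Platinum-catalysed syn-addition of triethoxysilane to 31, with silicon at the less hindered C10, gives the alkenylsilane F5. Silver fluoride-mediated protodesilylation of F5 in aqueous THF–MeOH, with retention, gives 32.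

## Further compounds

F1 | step 18 | (4R,5S)-5-[(1R,2S,6R)-1-hydroxy-2,6-dimethyl-6-(triethylsilyloxy)non-7-yn-1-yl]-3-methylidene-4-[(2E)-3-methylhept-2-en-5-yn-1-yl]oxolan-2-one | C=C1C(=O)O[C@H]([C@H](O)[C@@H](C)CCC[C@@](C)(O[Si](CC)(CC)CC)C#CC)[C@@H]1C/C=C(\C)CC#CC
F2 | step 18 | 9,10-seco analogue of 30 with prop-1-ynyl on C8 and but-2-ynyl on C12 (tetrahydropyran-fused methylene lactone, 1R,2S,3R,4S,8R,12S,13R) | C=C1C(=O)O[C@@H]2[C@@H]([C@@H](C)CCC[C@@](C)(O[Si](CC)(CC)CC)C#CC)O[C@H](C[C@H]12)[C@@](C)(O)CC#CC
F3 | step 15 | methyl (2E,5E)-6-methyl-2-[(4,4,5,5-tetramethyl-1,3,2-dioxaborolan-2-yl)methyl]deca-2,5-dien-8-ynoate | CC#CC/C(C)=C/C/C=C(\CB1OC(C)(C)C(C)(C)O1)C(=O)OC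
F4 | step 7 | (4S)-3-[(3S,7R)-3,7-dimethyl-7-(triethylsilyloxy)dec-8-ynoyl]-4-phenyloxazolidin-2-one | O=C1OC[C@H](c2ccccc2)N1C(=O)C[C@@H](C)CCC[C@@](C)(O[Si](CC)(CC)CC)C#CC
F5 | step 20 | (1R,2S,3R,4S,8R,12S,13R)-3,13-epoxy-8,12-dihydroxy-10-(triethoxysilyl)cembra-9,15(17)-dien-16,2-olide (C8 and C11 cis on the olefin) | C=C1C(=O)O[C@@H]2[C@@H]3O[C@H](C[C@H]12)[C@@](C)(O)C/C([Si](OCC)(OCC)OCC)=C\[C@](C)(O)CCC[C@@H]3C
A1 | alternative 1 | 9,10-seco-diene of 32 (vinyl on C8, allyl on C12; tetrahydropyran and lactone complete) | C=C1C(=O)O[C@@H]2[C@@H]([C@@H](C)CCC[C@@](C)(O)C=C)O[C@H](C[C@H]12)[C@@](C)(O)CC=C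
A2 | alternative 2 | methyl (2Z,5E,8Z,10R,14S,15R)-2-(bromomethyl)-15-(tert-butyldimethylsilyloxy)-6,10,14-trimethyl-16-oxo-10-(triethylsilyloxy)hexadeca-2,5,8-trienoate | COC(=O)/C(CBr)=C/C/C=C(\C)C/C=C\[C@](C)(O[Si](CC)(CC)CC)CCC[C@H](C)[C@@H](O[Si](C)(C)C(C)(C)C)C=O
A3 | alternative 3 | (5R,6S)-5-[(2E)-but-2-en-1-yloxy]-1-diazo-6-methyl-6-(triethylsilyloxy)non-8-en-2-one | [N-]=[N+]=CC(=O)CC[C@@H](OC/C=C/C)[C@@](C)(O[Si](CC)(CC)CC)CC=C
A4 | alternative 3 | (2R,6R)-2-[(2S)-but-3-en-2-yl]-6-[(2S)-2-(triethylsilyloxy)pent-4-en-2-yl]oxan-3-one | C=C[C@H](C)[C@H]1O[C@H](CCC1=O)[C@@](C)(O[Si](CC)(CC)CC)CC=C
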